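**Retrosynthetic overview**

- Gravicycle 25 comes from the 22-membered (E)-C13=C14 alkene 23 by hydrogenation (alkene and three benzyl ethers) and fluoride desilylation at C1.
- The strategy rests on C14 being the benzylic carbon on ring A (the 1,3,5-substituted mono-phenol ring) and C13 being a plain methylene of the C1–C14 chain. A sulfur atom is placed between them, and Ramberg–Bäcklund extrusion of SO2 from the 23-membered sulfone 20 forms the C13–C14 bond.
- Sulfone 20 comes from cyclic sulfide 18, which is closed by attack of the C13 thiolate on the C14 benzylic bromide of seco compound 16. The macrocycle is the only ring built: it is closed as a 23-membered thia-ring and then contracted to 22.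
- 16 comes from diaryl ether 13, made by Ullmann coupling of ring B phenol 10 with ring A bromo ester 12. 10 comes from 3,4,5-trihydroxybenzaldehyde and a C12 alkenyl Grignard reagent, with (R)-C1 set by CBS reduction.

Key step: step 15

Remark: the chain is numbered C1 (carbinol carbon on ring B, the dihydroxyphenyl ring) to C14. 12-Bromododec-1-ene is assumed to be commercially available; its terminal alkene is the latent C13 thiol, which avoids protecting and activating a bromo alcohol. CBr2F2 is assumed to be obtainable.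

**Route**

Step 1
Reactants: 1 3,4,5-trihydroxybenzaldehyde
Product: 2 4-(allyloxy)-3,5-dihydroxybenzaldehyde
Conditions: allyl bromide (1.05 equiv), NaHCO3, NaI (cat.), DMF, 40 °C, N2
Reagents that add atoms: allyl bromide, C=CCBr
Why: The 4-OH, para to the formyl group and flanked by two hydroxyls, is much the most acidic phenol, so hydrogen carbonate should form only its phenoxide and the Williamson alkylation with one equivalent of halide should go at O4.

Step 2
Reactants: 2 4-(allyloxy)-3,5-dihydroxybenzaldehyde
Product: 3 4-(allyloxy)-3,5-bis(benzyloxy)benzaldehyde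
Conditions: BnBr (2.3 equiv), K2CO3, DMF, rt
Reagents that add atoms: benzyl bromide, BrCc1ccccc1
Why: Williamson benzylation of the two equivalent remaining phenols is routine and leaves the allyl ether and the aldehyde untouched.

Step 3
Reactants: 3 4-(allyloxy)-3,5-bis(benzyloxy)benzaldehyde; 4 12-bromododec-1-ene
Product: 6 rac-1-[4-(allyloxy)-3,5-bis(benzyloxy)phenyl]tridec-12-en-1-ol, via dodec-11-enylmagnesium bromide 5 (not isolated)
Conditions: 4, Mg, I2 (cat.), THF, 40 °C; then 3, THF, −78 → 0 °C; aq. NH4Cl
Reagents that add atoms: none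
Why: Grignard addition of a primary alkylmagnesium bromide to an aromatic aldehyde forms the C1–C2 bond; the terminal alkene and the ethers are inert, and the racemic carbinol is erased in step 4.

Step 4
Reactants: 6 rac-1-[4-(allyloxy)-3,5-bis(benzyloxy)phenyl]tridec-12-en-1-ol
Product: 7 1-[4-(allyloxy)-3,5-bis(benzyloxy)phenyl]tridec-12-en-1-one
Conditions: Dess–Martin periodinane, CH2Cl2, rt
Reagents that add atoms: none
Why: Dess–Martin oxidation of a secondary benzylic alcohol is neutral and does not touch alkenes or aryl ethers.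

Step 5
Reactants: 7 1-[4-(allyloxy)-3,5-bis(benzyloxy)phenyl]tridec-12-en-1-one
Product: 8 (R)-1-[4-(allyloxy)-3,5-bis(benzyloxy)phenyl]tridec-12-en-1-ol
Conditions: (S)-2-methyl-CBS-oxazaborolidine (0.2 equiv), catecholborane (2 equiv), toluene, −78 °C; aq. work-up
Reagents that add atoms: none
Why: Corey–Bakshi–Shibata reduction, in which the (S)-oxazaborolidine binds the aryl n-alkyl ketone with the aryl group as the large substituent and delivers hydride to the Si face to give the (R)-carbinol; catecholborane is used because at −78 °C it does not hydroborate the two alkenes.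

Step 6
Reactants: 8 (R)-1-[4-(allyloxy)-3,5-bis(benzyloxy)phenyl]tridec-12-en-1-ol
Product: 9 (R)-1-[4-(allyloxy)-3,5-bis(benzyloxy)phenyl]tridec-12-enyl tert-butyldimethylsilyl ether
Conditions: TBSCl, imidazole, DMF, rt
Reagents that add atoms: tert-butyldimethylsilyl chloride, CC(C)(C)[Si](C)(C)Cl
Why: Standard silylation of a secondary alcohol, which does not affect the C1 configuration and gives a group that withstands base, hydride, radical conditions and the later hydrogenolysis.

Step 7
Reactants: 9 (R)-1-[4-(allyloxy)-3,5-bis(benzyloxy)phenyl]tridec-12-enyl tert-butyldimethylsilyl ether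
Product: 10 (R)-2,6-bis(benzyloxy)-4-[1-(tert-butyldimethylsilyloxy)tridec-12-enyl]phenol
Conditions: Pd(PPh3)4 (5 mol%), morpholine, THF, rt
Reagents that add atoms: none
Why: Tsuji–Trost deallylation, in which zerovalent palladium ionises only the aryl allyl ether to a π-allyl complex that morpholine captures; the isolated terminal alkene and the benzyl and silyl ethers are unaffected.

Step 8
Reactants: 11 methyl 3-bromo-5-hydroxybenzoate
Product: 12 methyl 3-(benzyloxy)-5-bromobenzoate
Conditions: BnBr, K2CO3, acetone, reflux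
Reagents that add atoms: benzyl bromide, BrCc1ccccc1
Why: Williamson benzylation of the single phenol of ring A.

Step 9
Reactants: 10 (R)-2,6-bis(benzyloxy)-4-[1-(tert-butyldimethylsilyloxy)tridec-12-enyl]phenol; 12 methyl 3-(benzyloxy)-5-bromobenzoate
Product: 13 methyl 3-(benzyloxy)-5-{2,6-bis(benzyloxy)-4-[(R)-1-(tert-butyldimethylsilyloxy)tridec-12-enyl]phenoxy}benzoate
Conditions: CuI (20 mol%), picolinic acid (40 mol%), K3PO4 (anhydrous), DMSO, 90 °C, Ar
Reagents that add atoms: none
Why: Ullmann-type copper-catalysed O-arylation with the picolinic acid ligand system suited to 2,6-disubstituted phenols; the aryl bromide is unhindered, and anhydrous phosphate spares the methyl ester and the silyl ether.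

Step 10
Reactants: 13 methyl 3-(benzyloxy)-5-{2,6-bis(benzyloxy)-4-[(R)-1-(tert-butyldimethylsilyloxy)tridec-12-enyl]phenoxy}benzoate
Product: 14 [3-(benzyloxy)-5-{2,6-bis(benzyloxy)-4-[(R)-1-(tert-butyldimethylsilyloxy)tridec-12-enyl]phenoxy}phenyl]methanol
Conditions: i-Bu2AlH (3 equiv), CH2Cl2, −78 → 0 °C; Rochelle salt work-up
Reagents that add atoms: none
Why: Hydride reduction of the benzoate to the benzylic alcohol that becomes C14; at low temperature the alkene and all ethers are untouched.

Step 11
Reactants: 14 [3-(benzyloxy)-5-{2,6-bis(benzyloxy)-4-[(R)-1-(tert-butyldimethylsilyloxy)tridec-12-enyl]phenoxy}phenyl]methanol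
Product: 15 S-[(R)-13-{3,5-bis(benzyloxy)-4-[3-(benzyloxy)-5-(hydroxymethyl)phenoxy]phenyl}-13-(tert-butyldimethylsilyloxy)tridecyl] ethanethioate
Conditions: AcSH (5 equiv), 2,2-dimethoxy-2-phenylacetophenone (10 mol%), hν 365 nm, degassed THF, rt
Reagents that add atoms: thioacetic acid, CC(=O)S
Why: Radical thiol–ene addition, in which the acetylthiyl radical adds to the terminal carbon C13 of the monosubstituted alkene (anti-Markovnikov) to put sulfur on C13; the free benzylic alcohol and the ethers do not interfere.

Step 12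
Reactants: 15 S-[(R)-13-{3,5-bis(benzyloxy)-4-[3-(benzyloxy)-5-(hydroxymethyl)phenoxy]phenyl}-13-(tert-butyldimethylsilyloxy)tridecyl] ethanethioate
Product: 16 S-[(R)-13-{3,5-bis(benzyloxy)-4-[3-(benzyloxy)-5-(bromomethyl)phenoxy]phenyl}-13-(tert-butyldimethylsilyloxy)tridecyl] ethanethioate
Conditions: CBr4, PPh3, CH2Cl2, 0 °C
Reagents that add atoms: carbon tetrabromide, BrC(Br)(Br)Br
Why: Appel bromination of the primary benzylic alcohol under near-neutral conditions that the thioester and silyl ether tolerate.

Step 13
Reactants: 16 S-[(R)-13-{3,5-bis(benzyloxy)-4-[3-(benzyloxy)-5-(bromomethyl)phenoxy]phenyl}-13-(tert-butyldimethylsilyloxy)tridecyl] ethanethioate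
Product: 18 23-membered cyclic sulfide (sulfur between C13 and C14; (R)-C1 silyl ether; three benzyl ethers), via bromo thiolate 17 (not isolated)
Conditions: K2CO3 (5 equiv), degassed MeOH/THF, slow addition of 16 by syringe pump to about 1 mM, rt
Reagents that add atoms: none
Why: Methanolysis of the thioacetate releases the C13 thiolate, which under high dilution displaces the benzylic bromide at C14 in an intramolecular SN2 reaction (soft nucleophile, the most reactive electrophilic carbon) and closes the 23-membered ring.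

Step 14
Reactants: 18 23-membered cyclic sulfide
Product: 20 23-membered cyclic sulfone (sulfur between C13 and C14; (R)-C1 silyl ether; three benzyl ethers), via macrocyclic sulfoxide 19 (not isolated)
Conditions: mCPBA (2.3 equiv), NaHCO3, CH2Cl2, 0 °C → rt
Reagents that add atoms: meta-chloroperoxybenzoic acid, OOC(=O)c1cccc(Cl)c1
Why: Peracid oxidation of the sulfide through the sulfoxide to the sulfone; sulfur is far more nucleophilic than the alkoxyarenes, and the buffer protects the silyl ether.

Step 15
Reactants: 20 23-membered cyclic sulfone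
Product: 23 22-membered (E)-C13=C14 alkene (styrene on ring A; (R)-C1 silyl ether; three benzyl ethers), via alpha-bromo sulfone 21 (not isolated), via episulfone 22 (not isolated)
Conditions: CBr2F2, KOH/Al2O3, t-BuOH/CH2Cl2, 0 °C → rt
Reagents that add atoms: dibromodifluoromethane, BrC(Br)(F)F (its bromine is carried only by intermediate 21; none of its atoms remains in 23)
Why: This is a Ramberg–Bäcklund reaction with in situ halogenation, an established tactic for macrocyclic benzylic sulfones: KOH on alumina deprotonates the more acidic benzylic α-carbon C14, and the carbanion takes bromine from CBr2F2 to give 21. Deprotonation at C13 then displaces bromide in a 1,3-elimination (3-exo-tet), forming the C13–C14 bond and episulfone 22, which loses SO2 cheletropically (taken up by KOH) to leave the C13=C14 alkene. The macrocycle is thus closed by ring contraction rather than end-to-end cyclisation: the bond joins two atoms already held 1,3 across sulfur, and the 23-membered thia-ring becomes the 22-membered ring of the target. No stereocentre is created and C1 is remote and untouched; the E geometry expected from the less crowded trans-episulfone does not matter because step 16 saturates the alkene. The step needs halogenation only at the sulfone α-carbons, which the carbanion-mediated halogen transfer secures since the arenes are not attacked, and bromination at C13 instead would converge on the same episulfone; CBr2F2 is chosen because difluorocarbene adds to the new styrene far less readily than dichlorocarbene would. The silyl ether and benzyl ethers are stable to KOH/Al2O3 at room temperature.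

Step 16
Reactants: 23 22-membered (E)-C13=C14 alkene
Product: 24 (R)-C1 tert-butyldimethylsilyl ether of Gravicycle (saturated chain; three free phenols)
Conditions: H2 (1 atm), 10% Pd/C, EtOAc, rt
Reagents that add atoms: none
Why: Heterogeneous hydrogenation saturates the styrene and hydrogenolyses the three aryl benzyl ethers; in neutral EtOAc the benzylic C1–O bond should be kept by its silyl group, so the stereocentre is preserved.

Step 17
Reactants: 24 (R)-C1 tert-butyldimethylsilyl ether of Gravicycle
Product: 25 Gravicycle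
Conditions: Bu4NF, AcOH (1:1), THF, 0 °C → rt
Reagents that add atoms: none
Why: Fluoride cleavage of the Si–O bond under buffered, non-acidic conditions should free the carbinol without ionising the benzylic C1–O bond, so the (R) configuration is retained and the target results.

**Compound list**

1 | 3,4,5-trihydroxybenzaldehyde | O=Cc1cc(O)c(O)c(O)c1 | starting material
2 | 4-(allyloxy)-3,5-dihydroxybenzaldehyde | O=Cc1cc(O)c(OCC=C)c(O)c1 | intermediate
3 | 4-(allyloxy)-3,5-bis(benzyloxy)benzaldehyde | O=Cc1cc(OCc2ccccc2)c(OCC=C)c(OCc2ccccc2)c1 | intermediate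
4 | 12-bromododec-1-ene | C=CCCCCCCCCCCBr | starting material
5 | dodec-11-enylmagnesium bromide | C=CCCCCCCCCCC[Mg]Br | intermediate (not isolated)
6 | rac-1-[4-(allyloxy)-3,5-bis(benzyloxy)phenyl]tridec-12-en-1-ol | C=CCCCCCCCCCCC(O)c1cc(OCc2ccccc2)c(OCC=C)c(OCc2ccccc2)c1 | intermediate
7 | 1-[4-(allyloxy)-3,5-bis(benzyloxy)phenyl]tridec-12-en-1-one | C=CCCCCCCCCCCC(=O)c1cc(OCc2ccccc2)c(OCC=C)c(OCc2ccccc2)c1 | intermediate
8 | (R)-1-[4-(allyloxy)-3,5-bis(benzyloxy)phenyl]tridec-12-en-1-ol | C=CCCCCCCCCCC[C@@H](O)c1cc(OCc2ccccc2)c(OCC=C)c(OCc2ccccc2)c1 | intermediate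
9 | (R)-1-[4-(allyloxy)-3,5-bis(benzyloxy)phenyl]tridec-12-enyl tert-butyldimethylsilyl ether | C=CCCCCCCCCCC[C@@H](O[Si](C)(C)C(C)(C)C)c1cc(OCc2ccccc2)c(OCC=C)c(OCc2ccccc2)c1 | intermediate
10 | (R)-2,6-bis(benzyloxy)-4-[1-(tert-butyldimethylsilyloxy)tridec-12-enyl]phenol | C=CCCCCCCCCCC[C@@H](O[Si](C)(C)C(C)(C)C)c1cc(OCc2ccccc2)c(O)c(OCc2ccccc2)c1 | intermediate
11 | methyl 3-bromo-5-hydroxybenzoate | COC(=O)c1cc(O)cc(Br)c1 | starting material
12 | methyl 3-(benzyloxy)-5-bromobenzoate | COC(=O)c1cc(OCc2ccccc2)cc(Br)c1 | intermediate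
13 | methyl 3-(benzyloxy)-5-{2,6-bis(benzyloxy)-4-[(R)-1-(tert-butyldimethylsilyloxy)tridec-12-enyl]phenoxy}benzoate | C=CCCCCCCCCCC[C@@H](O[Si](C)(C)C(C)(C)C)c1cc(OCc2ccccc2)c(Oc2cc(OCc3ccccc3)cc(c2)C(=O)OC)c(OCc2ccccc2)c1 | intermediate
14 | ring A benzylic alcohol from 13 | C=CCCCCCCCCCC[C@@H](O[Si](C)(C)C(C)(C)C)c1cc(OCc2ccccc2)c(Oc2cc(OCc3ccccc3)cc(CO)c2)c(OCc2ccccc2)c1 | intermediate
15 | C13 thioacetate, ring A benzylic alcohol | CC(=O)SCCCCCCCCCCCC[C@@H](O[Si](C)(C)C(C)(C)C)c1cc(OCc2ccccc2)c(Oc2cc(OCc3ccccc3)cc(CO)c2)c(OCc2ccccc2)c1 | intermediate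
16 | C13 thioacetate, C14 benzylic bromide (seco compound) | CC(=O)SCCCCCCCCCCCC[C@@H](O[Si](C)(C)C(C)(C)C)c1cc(OCc2ccccc2)c(Oc2cc(OCc3ccccc3)cc(CBr)c2)c(OCc2ccccc2)c1 | intermediate
17 | potassium C13 thiolate, C14 benzylic bromide | [K+].[S-]CCCCCCCCCCCC[C@@H](O[Si](C)(C)C(C)(C)C)c1cc(OCc2ccccc2)c(Oc2cc(OCc3ccccc3)cc(CBr)c2)c(OCc2ccccc2)c1 | intermediate (not isolated)
18 | 23-membered cyclic sulfide, (R)-C1 silyl ether, three benzyl ethers | C(c1ccccc1)Oc1cc2cc(c1)Oc1c(OCc3ccccc3)cc(cc1OCc1ccccc1)[C@H](O[Si](C)(C)C(C)(C)C)CCCCCCCCCCCCSC2 | intermediate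
19 | 23-membered cyclic sulfoxide (mixture at sulfur) | C(c1ccccc1)Oc1cc2cc(c1)Oc1c(OCc3ccccc3)cc(cc1OCc1ccccc1)[C@H](O[Si](C)(C)C(C)(C)C)CCCCCCCCCCCCS(=O)C2 | intermediate (not isolated)
20 | 23-membered cyclic sulfone, (R)-C1 silyl ether, three benzyl ethers | C(c1ccccc1)Oc1cc2cc(c1)Oc1c(OCc3ccccc3)cc(cc1OCc1ccccc1)[C@H](O[Si](C)(C)C(C)(C)C)CCCCCCCCCCCCS(=O)(=O)C2 | intermediate
21 | C14-bromo sulfone (mixture at C14) | C(c1ccccc1)Oc1cc2cc(c1)Oc1c(OCc3ccccc3)cc(cc1OCc1ccccc1)[C@H](O[Si](C)(C)C(C)(C)C)CCCCCCCCCCCCS(=O)(=O)C2Br | intermediate (not isolated)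
22 | C13–C14 episulfone (thiirane 1,1-dioxide fused in the macrocycle; mixture at C13 and C14) | C(c1ccccc1)Oc1cc2cc(c1)Oc1c(OCc3ccccc3)cc(cc1OCc1ccccc1)[C@H](O[Si](C)(C)C(C)(C)C)CCCCCCCCCCCC3C2S3(=O)=O | intermediate (not isolated)
23 | 22-membered (E)-C13=C14 alkene, (R)-C1 silyl ether, three benzyl ethers | C(c1ccccc1)Oc1cc(/C=C/CCCCCCCCCCC[C@@H](O[Si](C)(C)C(C)(C)C)c2cc(OCc3ccccc3)c(O4)c(OCc3ccccc3)c2)cc4c1 | intermediate
24 | (R)-C1 tert-butyldimethylsilyl ether of Gravicycle | Oc1cc2cc(c1)Oc1c(O)cc(cc1O)[C@H](O[Si](C)(C)C(C)(C)C)CCCCCCCCCCCCC2 | intermediate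
25 | Gravicycle, (R) at C1 | Oc1cc2cc(c1)Oc1c(O)cc(cc1O)[C@H](O)CCCCCCCCCCCCC2 | target

**Step count**

Total: 17 steps. Longest linear sequence: 16 steps (from 1 through steps 1–7 and 9–17); step 8 is a one-step side branch.

**Steps most likely to fail**

1. Step 15. The risk is a second bromination at C14 before ring closure to the episulfone, or consumption of CBr2F2 by the base so that halogen transfer stalls. The fallback sets out from sulfide 18 and returns at alkene 23, installing exactly one halogen before the sulfone exists. Sulfide 18 is treated with N-chlorosuccinimide in CH2Cl2 at 0 °C, which chlorinates the benzylic α-carbon through the aryl-stabilised thionium ion to give the C14-chloro sulfide F1. This is oxidised directly with mCPBA and NaHCO3 to the C14-chloro sulfone F2. KOt-Bu in THF at −78 → 0 °C then effects the classical Ramberg–Bäcklund reaction through episulfone 22 to 23.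

2. Step 13. The risk is intermolecular S-alkylation (dimers and oligomers) outrunning ring closure, or methanolysis of the benzylic bromide before the thioacetate is cleaved. The fallback sets out from alcohol 14 and returns at sulfide 18, closing the ring at the other carbon–sulfur bond by a radical process. Mitsunobu reaction of 14 with thioacetic acid (PPh3, DIAD, THF, 0 °C) should give the ring A benzylic thioacetate F3. K2CO3 in degassed MeOH/THF releases the benzylic thiol F4. Irradiation of a dilute degassed solution at 365 nm with 2,2-dimethoxy-2-phenylacetophenone should then add the C14 thiyl radical intramolecularly to the terminal alkene carbon C13 (anti-Markovnikov thiol–ene macrocyclisation) to give 18.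

3. Step 9. The risk is slow O-arylation of the doubly ortho-substituted phenoxide, with reductive debromination of 12 or ester hydrolysis competing at 90 °C. The fallback sets out from bromide 12 and returns at diaryl ether 13, replacing the Ullmann coupling by a room-temperature oxidative Chan–Lam–Evans coupling. Miyaura borylation of 12 (B2pin2, PdCl2(dppf), KOAc, dioxane, 80 °C) gives the pinacol boronate F5. NaIO4 and NH4OAc in acetone/water convert it to the boronic acid F6. F6 is then coupled with phenol 10 using Cu(OAc)2, pyridine and 4 Å molecular sieves in CH2Cl2 under air; this coupling with divalent copper is known to accept 2,6-disubstituted phenols.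

**Further compounds**

F1 | step 15 | C14-chloro derivative of cyclic sulfide 18 | C(c1ccccc1)Oc1cc2cc(c1)Oc1c(OCc3ccccc3)cc(cc1OCc1ccccc1)[C@H](O[Si](C)(C)C(C)(C)C)CCCCCCCCCCCCSC2Cl
F2 | step 15 | C14-chloro sulfone | C(c1ccccc1)Oc1cc2cc(c1)Oc1c(OCc3ccccc3)cc(cc1OCc1ccccc1)[C@H](O[Si](C)(C)C(C)(C)C)CCCCCCCCCCCCS(=O)(=O)C2Cl
F3 | step 13 | ring A benzylic thioacetate of 14 | C=CCCCCCCCCCC[C@@H](O[Si](C)(C)C(C)(C)C)c1cc(OCc2ccccc2)c(Oc2cc(OCc3ccccc3)cc(CSC(C)=O)c2)c(OCc2ccccc2)c1
F4 | step 13 | ring A benzylic thiol | C=CCCCCCCCCCC[C@@H](O[Si](C)(C)C(C)(C)C)c1cc(OCc2ccccc2)c(Oc2cc(OCc3ccccc3)cc(CS)c2)c(OCc2ccccc2)c1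
F5 | step 9 | methyl 3-(benzyloxy)-5-(4,4,5,5-tetramethyl-1,3,2-dioxaborolan-2-yl)benzoate | COC(=O)c1cc(OCc2ccccc2)cc(c1)B1OC(C)(C)C(C)(C)O1
F6 | step 9 | [3-(benzyloxy)-5-(methoxycarbonyl)phenyl]boronic acid | COC(=O)c1cc(OCc2ccccc2)cc(c1)B(O)O
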